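The earlier runs and the new flask stem from a simulated flask for an exercise, and the scatter is random.

What I looked at first was the leftover: the north run still held 5% of its substrate at 15.0 h. This flask is that same run carried on to 4.0 d, where I had to choose the next step.

common to all: temperature 0 °C

| charge | substrate | remark | time |
|---|---|---|---|
| north | 0.050 M | the very flask that is asked about, followed so far |  |
| south | 0.034 M | run made earlier |  |
| flask | 0.050 M |  | 4.0 d |

| run | time / h | target / % | substrate / % |
|---|---|---|---|
| north | 15.0 | 27 | 5 |
| north | 30.0 | 22 | 0 |
| north | 40.0 | 18 | 0 |
| north | 60.0 | 13 | 1 |
| south | 6.00 | 24 | 33 |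
| south | 20.0 | 27 | 0 |
| south | 30.0 | 23 | 1 |
| south | 48.0 | 15 | 0 |

(scatter of a reading: 1.5 percentage points)

* target, in percent of the substrate first charged, at 4.0 d
* what to do for the largest gain in target; "none" if nothing gains more than 2 percentage points (grey / blue / red / teal / none)
* target present, with what was taken out counted in, in percent of the substrate first charged, after grey
* target present, with what was taken out counted in, in percent of the substrate first charged, after red

- grey: at 4.0 d take out 90% of the target then present, then wait 30 h
- blue: at 4.0 d raise the temperature by 25 K, then wait 30 h
- red: at 4.0 d add substrate, 50.0% of the amount charged, then wait 30 h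
- teal: change nothing and wait 30 h more

- removed target is counted in
- additions bring no volume worth counting
- the earlier runs do not show what temperature does; that part of a forecast is a guess

1. From the south reading of 33% at 6.00 h I read 3.75 h as the substrate half-life, the time in which the substrate falls to half of what stands at that moment. The north reading gave 3.47 h at the higher charge, so I took the loss as first order.

2. Up to 4.0 d the flask counted 25.6 half-lives. Because the half-life is far shorter than that wait, I expected hardly any substrate in the flask by then.

3. The north target fell from 27% to 13% between 15.0 h and 60.0 h. I read this as a fade with a half-life of 42.7 h, which gave me 7.24% at 4.0 d.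

4. I gave added substrate 8.00 half-lives in 30 h, which on my reckoning leaves 0.391% of the addition. The south reading put 35.8% of the used substrate into target, so red offered about 17.9% of the first charge before fading. Grey, on my reckoning, saved 6.52%, so red offered more than grey, and I chose red.

5. The forecast gave 7% at 4.0 d, 6.7% after grey and 15.6% after red. It also chose red, and of blue it said: “no substrate remains, so heat only speeds the loss”.

6. The flask gave 10.0% at 4.0 d, 13.8% after grey and 20.2% after red. The best step was blue, with a gain of 23 percentage points, against 10 points for red, 3.7 points for grey and −0.86 points for teal.

    substrate → target (k = 0.00120 /min, Ea = 95.0 kJ/mol)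
    substrate → side product (k = 0.00180 /min, Ea = 90.0 kJ/mol)
    target ⇌ isomer of the product (K = 3.60, k = 4.60 × 10⁻⁴ /min, Ea = 95.0 kJ/mol, ΔH = −75.0 kJ/mol)
    (constants at 0 °C)

The forecast and the flask parted on blue: at 96.0 h the flask held 0% substrate and 30.0% isomer of the product, and heating still gained target. On this flask, 9.60 h is 2.56 half-lives, which leaves 17.0% substrate; the flask stood at 17.8%. The repeat at −25 °C, with the same charge and time, kept 75% substrate at 96.0 h. That is 0.423 of the repeat's own half-lives where the flask at 0 °C counted 25.6, so the repeat's half-life was 227 h, and the repeat held 8.68% target.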